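**Retrosynthetic overview**
1. Sikokianin A is a 3,3''-linked biflavanone, (2S,3S,2''S,3''S), 2,3-cis in both halves. The five benzyl ethers are removed last. Before that, the O1–C8a and O1''–C8a'' bonds of the two pyranone rings (rings C) are cut back to C2/C2'' carbinols and ortho-fluoro aryl ketones (alkoxide SNAr, retention at C2 and C2'').
2. Feature used: with C2 and C2'' as ketones, C3 and C3'' each lie between two aryl carbonyls (C2=O/C4=O and C2''=O/C4''=O) and epimerise freely. Of the four carbonyls only C2=O and C2''=O (4-alkoxybenzoyl) are open to a catalyst, because C4=O and C4''=O are flanked by F and OBn on the A rings.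
3. Key disconnection: the C2–H and C2''–H bonds, made by one twofold asymmetric transfer hydrogenation with dynamic kinetic resolution of acyclic tetraketone 16. This sets C2, C3, C3'' and C2'' together.
4. Tetraketone 16 comes from C-aroylation at C3'' of triketone 12. The C3–C3'' bond of 12 is made by alkylating 1,3-diketone 11 with bromo ketone 8. Both 11 and 8 are made from one acetophenone 6, which comes from the aryllithium of benzylated, brominated 5-fluororesorcinol and a Weinreb amide.
5. Ring order: the A rings come with 5-fluororesorcinol and the B rings with the aroyl chlorides. Both pyranone rings close together in step 10, after the key step, which closes no ring.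

Key step: step 9

Remark: flavanone numbering (C2, C3, C4; doubly primed for the 4-hydroxyphenyl half) is used for the acyclic compounds too. N-Methoxy-N-methylacetamide is taken as purchased. Acetophenone 6 is made on a scale that serves both step 4 and step 5.

**Route**

Step 1
Reactants: 1 5-fluororesorcinol
Product: 2 1,3-bis(benzyloxy)-5-fluorobenzene
Conditions: BnBr, K2CO3, DMF, 60 °C
Reagents that add atoms: benzyl bromide, BrCc1ccccc1
Why: Williamson ether synthesis on both phenols; benzyl ethers should survive organolithium, enolate and transfer-hydrogenation conditions and leave by hydrogenolysis at the end.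

Step 2
Reactants: 2 1,3-bis(benzyloxy)-5-fluorobenzene
Product: 3 1,5-bis(benzyloxy)-2-bromo-3-fluorobenzene
Conditions: NBS (1 equiv), MeCN, 0 °C → rt, dark
Reagents that add atoms: N-bromosuccinimide, O=C1CCC(=O)N1Br
Why: Electrophilic aromatic bromination should go para to one benzyloxy group and ortho to the other (the position next to fluorine), not into the more crowded position between the two ethers, as is usual for 5-substituted resorcinol diethers; one equivalent at low temperature limits dibromination.

Step 3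
Reactants: 3 1,5-bis(benzyloxy)-2-bromo-3-fluorobenzene; 4 N-methoxy-N-methylacetamide
Product: 6 1-[2,4-bis(benzyloxy)-6-fluorophenyl]ethan-1-one, via aryllithium 5 (not isolated)
Conditions: n-BuLi, THF, −78 °C; then 4, −78 °C; 1 M HCl
Reagents that add atoms: none
Why: Bromine–lithium exchange at −78 °C (cold enough that the ortho-fluoro aryllithium does not lose LiF to an aryne) followed by Weinreb ketone synthesis, in which the N-methoxy amide stops the addition at the ketone stage.

Step 4
Reactants: 6 1-[2,4-bis(benzyloxy)-6-fluorophenyl]ethan-1-one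
Product: 8 1-[2,4-bis(benzyloxy)-6-fluorophenyl]-2-bromoethan-1-one, via trimethylsilyl enol ether 7 (not isolated)
Conditions: Me3SiOTf, Et3N, CH2Cl2, 0 °C; then NBS (1.0 equiv), −78 → 0 °C; aq. NaHCO3
Reagents that add atoms: N-bromosuccinimide, O=C1CCC(=O)N1Br
Why: Soft enolisation to the silyl enol ether followed by electrophilic α-bromination with NBS; the enol ether is far more nucleophilic than the acyl-bearing arene, so one equivalent of NBS at low temperature should give the monobromo ketone without ring bromination and without strong acid near the benzyl ethers.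

Step 5
Reactants: 6 1-[2,4-bis(benzyloxy)-6-fluorophenyl]ethan-1-one; 9 4-methoxybenzoyl chloride
Product: 11 1-[2,4-bis(benzyloxy)-6-fluorophenyl]-3-(4-methoxyphenyl)propane-1,3-dione, via lithium enolate 10 (not isolated)
Conditions: LiN(SiMe3)2 (2.2 equiv), THF, −78 °C; then 9, −78 → 0 °C; 1 M HCl
Reagents that add atoms: none
Why: Claisen-type C-acylation of a lithium enolate by an aroyl chloride; the second equivalent of base takes up the more acidic 1,3-diketone as it forms, and the low temperature keeps the enolate oxygen from displacing the ortho fluoride.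

Step 6
Reactants: 11 1-[2,4-bis(benzyloxy)-6-fluorophenyl]-3-(4-methoxyphenyl)propane-1,3-dione; 8 1-[2,4-bis(benzyloxy)-6-fluorophenyl]-2-bromoethan-1-one
Product: 12 1,4-bis[2,4-bis(benzyloxy)-6-fluorophenyl]-2-(4-methoxybenzoyl)butane-1,4-dione (racemic, C3 labile)
Conditions: K2CO3, acetone, rt
Reagents that add atoms: none
Why: C-alkylation of a 1,3-diketone enolate by an α-bromo ketone (SN2 at a primary carbon activated by the carbonyl) makes the C3–C3'' bond; the 2-substituted diketone formed is too hindered to alkylate again.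

Step 7
Reactants: 13 4-(benzyloxy)benzoic acid
Product: 14 4-(benzyloxy)benzoyl chloride
Conditions: (COCl)2, DMF (cat.), CH2Cl2, 0 °C → rt
Reagents that add atoms: oxalyl chloride, O=C(Cl)C(=O)Cl
Why: Acid chloride formation through the chloroiminium salt from DMF and oxalyl chloride; the benzyl ether is not touched.

Step 8
Reactants: 12 1,4-bis[2,4-bis(benzyloxy)-6-fluorophenyl]-2-(4-methoxybenzoyl)butane-1,4-dione; 14 4-(benzyloxy)benzoyl chloride
Product: 16 1,4-bis[2,4-bis(benzyloxy)-6-fluorophenyl]-2-[4-(benzyloxy)benzoyl]-3-(4-methoxybenzoyl)butane-1,4-dione (tetraketone; C3 and C3'' labile), via dilithium dienediolate 15 (not isolated)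
Conditions: LiN(SiMe3)2 (3.2 equiv), THF, −78 °C; then 14, −78 → −20 °C; 1 M HCl
Reagents that add atoms: none
Why: Dianion acylation: the first equivalent of base parks the 1,3-diketone as its enolate, the second forms the less stabilised and more nucleophilic ketone enolate at C3'', which should take the aroyl chloride at carbon, and the third takes up the new diketone.

Step 9
Reactants: 16 1,4-bis[2,4-bis(benzyloxy)-6-fluorophenyl]-2-[4-(benzyloxy)benzoyl]-3-(4-methoxybenzoyl)butane-1,4-dione
Product: 19 (2S,3S)-1,4-bis[2,4-bis(benzyloxy)-6-fluorophenyl]-2-{(S)-[4-(benzyloxy)phenyl](hydroxy)methyl}-3-[(S)-hydroxy(4-methoxyphenyl)methyl]butane-1,4-dione (syn,syn-diol), via anisyl-side hydroxy triketone 17 (not isolated), via benzyloxyphenyl-side hydroxy triketone 18 (not isolated)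
Conditions: RuCl(p-cymene)[(S,S)-TsDPEN] (10 mol %), HCO2H–Et3N (5:2), DMF, 40 °C
Reagents that add atoms: none
Why: Formate turns the 16-electron ruthenium amide into the divalent ruthenium hydride, which passes Ru–H and N–H to an aryl ketone through a six-membered outer-sphere transition state (Noyori–Ikariya asymmetric transfer hydrogenation), once at each 4-alkoxybenzoyl carbonyl, the two possible orders running through 17 and 18. The closest known reaction type is the Ru–TsDPEN transfer hydrogenation with dynamic kinetic resolution of 2-alkyl-1,3-diketones and of α-alkyl β-keto esters and amides carrying an aryl ketone, which gives syn β-hydroxy carbonyl compounds; here it is used twice in one molecule. No ring closes in this step. C2 and C2'' are set by the catalyst: the (S,S) ligand delivers hydride to the face that turns acetophenone into (S)-1-phenylethanol, the aryl group lying against the p-cymene ligand, which is S for both carbinols. C3 and C3'' are set by the substrate through the labile α-centres: under Et3N each 1,3-diketone epimerises through its enol faster than it is reduced, and the epimer that reacts should have C3–H on the aryl side, the bulky C3–C3'' bond anti to the incoming hydride and the fluoroaroyl group next to the carbonyl oxygen, which is the syn arrangement (S at C3 and C3''). The step needs site selectivity among four ketones; it should come from the 2,4-bis(benzyloxy)-6-fluorobenzoyl carbonyls being flanked by two ortho substituents and deactivated by two alkoxy donors, while a half that has been reduced keeps only one carbonyl at its α-centre and is configurationally fixed before the other half reacts.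

Step 10
Reactants: 19 syn,syn-diol
Product: 21 (2S,3S)-5,7-bis(benzyloxy)-3-{(2S,3S)-5,7-bis(benzyloxy)-2-[4-(benzyloxy)phenyl]-4-oxochroman-3-yl}-2-(4-methoxyphenyl)chroman-4-one, via dipotassium dialkoxide 20 (not isolated)
Conditions: KN(SiMe3)2 (2.1 equiv), 18-crown-6, THF, −78 → 0 °C; AcOH
Reagents that add atoms: none
Why: Intramolecular nucleophilic aromatic substitution (addition–elimination) of each alkoxide on the fluoride ortho to the C4 or C4'' carbonyl should close the two six-membered pyranone rings in preference to the seven-membered alternative; the C2–O and C2''–O bonds are not broken, so C2 and C2'' are retained and each syn aldol unit becomes a 2,3-cis flavanone.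

Step 11
Reactants: 21 pentabenzyl biflavanone
Product: 22 sikokianin A [(2S,3S)-3-[(2S,3S)-5,7-dihydroxy-2-(4-hydroxyphenyl)-4-oxochroman-3-yl]-5,7-dihydroxy-2-(4-methoxyphenyl)chroman-4-one]
Conditions: H2 (1 atm), Pd/C (10 wt %), EtOAc–MeOH, rt
Reagents that add atoms: none
Why: Hydrogenolysis of the five benzyl ethers over palladium under neutral conditions should leave the ketones, the methyl ether and the cyclic C2–O1 bonds alone and does not expose the base-sensitive C3 and C3'' centres to epimerisation.

**Compound list**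

1 | 5-fluororesorcinol | Oc1cc(O)cc(F)c1 | starting material
2 | 1,3-bis(benzyloxy)-5-fluorobenzene | Fc1cc(OCc2ccccc2)cc(OCc2ccccc2)c1 | intermediate
3 | 1,5-bis(benzyloxy)-2-bromo-3-fluorobenzene | Brc1c(F)cc(OCc2ccccc2)cc1OCc1ccccc1 | intermediate
4 | N-methoxy-N-methylacetamide | CC(=O)N(C)OC | starting material
5 | [2,4-bis(benzyloxy)-6-fluorophenyl]lithium | [Li]c1c(F)cc(OCc2ccccc2)cc1OCc1ccccc1 | intermediate (not isolated)
6 | 1-[2,4-bis(benzyloxy)-6-fluorophenyl]ethan-1-one | CC(=O)c1c(F)cc(OCc2ccccc2)cc1OCc1ccccc1 | intermediate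
7 | ({1-[2,4-bis(benzyloxy)-6-fluorophenyl]ethenyl}oxy)trimethylsilane (trimethylsilyl enol ether of 6) | C=C(O[Si](C)(C)C)c1c(F)cc(OCc2ccccc2)cc1OCc1ccccc1 | intermediate (not isolated)
8 | 1-[2,4-bis(benzyloxy)-6-fluorophenyl]-2-bromoethan-1-one | BrCC(=O)c1c(F)cc(OCc2ccccc2)cc1OCc1ccccc1 | intermediate
9 | 4-methoxybenzoyl chloride | COc1ccc(C(=O)Cl)cc1 | starting material
10 | lithium enolate of 6 | [Li]OC(=C)c1c(F)cc(OCc2ccccc2)cc1OCc1ccccc1 | intermediate (not isolated)
11 | 1-[2,4-bis(benzyloxy)-6-fluorophenyl]-3-(4-methoxyphenyl)propane-1,3-dione | COc1ccc(cc1)C(=O)CC(=O)c1c(F)cc(OCc2ccccc2)cc1OCc1ccccc1 | intermediate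
12 | 1,4-bis[2,4-bis(benzyloxy)-6-fluorophenyl]-2-(4-methoxybenzoyl)butane-1,4-dione (racemic, labile centre) | COc1ccc(cc1)C(=O)C(CC(=O)c1c(F)cc(OCc2ccccc2)cc1OCc1ccccc1)C(=O)c1c(F)cc(OCc2ccccc2)cc1OCc1ccccc1 | intermediate
13 | 4-(benzyloxy)benzoic acid | O=C(O)c1ccc(OCc2ccccc2)cc1 | starting material
14 | 4-(benzyloxy)benzoyl chloride | O=C(Cl)c1ccc(OCc2ccccc2)cc1 | intermediate
15 | dilithium dienediolate of 12 | COc1ccc(cc1)C(O[Li])=C(C=C(O[Li])c1c(F)cc(OCc2ccccc2)cc1OCc1ccccc1)C(=O)c1c(F)cc(OCc2ccccc2)cc1OCc1ccccc1 | intermediate (not isolated)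
16 | 1,4-bis[2,4-bis(benzyloxy)-6-fluorophenyl]-2-[4-(benzyloxy)benzoyl]-3-(4-methoxybenzoyl)butane-1,4-dione (tetraketone, C3 and C3'' labile) | COc1ccc(cc1)C(=O)C(C(=O)c1c(F)cc(OCc2ccccc2)cc1OCc1ccccc1)C(C(=O)c1ccc(OCc2ccccc2)cc1)C(=O)c1c(F)cc(OCc2ccccc2)cc1OCc1ccccc1 | intermediate
17 | (3S)-1,4-bis[2,4-bis(benzyloxy)-6-fluorophenyl]-2-[4-(benzyloxy)benzoyl]-3-[(S)-hydroxy(4-methoxyphenyl)methyl]butane-1,4-dione (C3'' still labile) | COc1ccc(cc1)[C@@H](O)[C@@H](C(=O)c1c(F)cc(OCc2ccccc2)cc1OCc1ccccc1)C(C(=O)c1ccc(OCc2ccccc2)cc1)C(=O)c1c(F)cc(OCc2ccccc2)cc1OCc1ccccc1 | intermediate (not isolated)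
18 | (2S)-1,4-bis[2,4-bis(benzyloxy)-6-fluorophenyl]-2-{(S)-[4-(benzyloxy)phenyl](hydroxy)methyl}-3-(4-methoxybenzoyl)butane-1,4-dione (C3 still labile) | COc1ccc(cc1)C(=O)C(C(=O)c1c(F)cc(OCc2ccccc2)cc1OCc1ccccc1)[C@H](C(=O)c1c(F)cc(OCc2ccccc2)cc1OCc1ccccc1)[C@H](O)c1ccc(OCc2ccccc2)cc1 | intermediate (not isolated)
19 | (2S,3S)-1,4-bis[2,4-bis(benzyloxy)-6-fluorophenyl]-2-{(S)-[4-(benzyloxy)phenyl](hydroxy)methyl}-3-[(S)-hydroxy(4-methoxyphenyl)methyl]butane-1,4-dione (syn,syn-diol) | COc1ccc(cc1)[C@@H](O)[C@@H](C(=O)c1c(F)cc(OCc2ccccc2)cc1OCc1ccccc1)[C@H](C(=O)c1c(F)cc(OCc2ccccc2)cc1OCc1ccccc1)[C@H](O)c1ccc(OCc2ccccc2)cc1 | intermediate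
20 | dipotassium dialkoxide of 19 | COc1ccc(cc1)[C@@H](O[K])[C@@H](C(=O)c1c(F)cc(OCc2ccccc2)cc1OCc1ccccc1)[C@H](C(=O)c1c(F)cc(OCc2ccccc2)cc1OCc1ccccc1)[C@H](O[K])c1ccc(OCc2ccccc2)cc1 | intermediate (not isolated)
21 | (2S,3S)-5,7-bis(benzyloxy)-3-{(2S,3S)-5,7-bis(benzyloxy)-2-[4-(benzyloxy)phenyl]-4-oxochroman-3-yl}-2-(4-methoxyphenyl)chroman-4-one | COc1ccc([C@H]2Oc3cc(OCc4ccccc4)cc(OCc4ccccc4)c3C(=O)[C@H]2[C@@H]2C(=O)c3c(OCc4ccccc4)cc(OCc4ccccc4)cc3O[C@@H]2c2ccc(OCc3ccccc3)cc2)cc1 | intermediate
22 | sikokianin A, (2S,3S,2''S,3''S) | COc1ccc([C@H]2Oc3cc(O)cc(O)c3C(=O)[C@H]2[C@@H]2C(=O)c3c(O)cc(O)cc3O[C@@H]2c2ccc(O)cc2)cc1 | target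

**Step count and risks**

Total steps: 11. Longest linear sequence: 9 (steps 1, 2, 3, 5, 6, 8, 9, 10, 11).

Steps most likely to fail:

Step 9 (key step). The 1,4-dicarbonyl array may cyclodehydrate to a furan in the acidic formate medium. The first-formed carbinol may trap the remaining 4-alkoxybenzoyl carbonyl as a five-membered lactol. The second reduction is doubly stereodifferentiating and may be slow or lose syn selectivity at C3''. The fallback runs the two resolutions one at a time around the last C–C bond formation and sets out from triketone 12. The same catalyst should reduce its single 4-methoxybenzoyl carbonyl with dynamic kinetic resolution to (2S)-1,4-bis[2,4-bis(benzyloxy)-6-fluorophenyl]-2-[(S)-hydroxy(4-methoxyphenyl)methyl]butane-1,4-dione F1, a plain 2-alkyl-1,3-diketone case. The carbinol is silylated (t-BuMe2SiOTf, 2,6-lutidine) to the tert-butyldimethylsilyl ether F2, which also removes the lactol pathway. Kinetic deprotonation of the CH2 group with LiN(SiMe3)2 and acylation with 14 gives the silyloxy triketone F3. A second transfer hydrogenation with the same catalyst gives the mono-silylated syn,syn-diol F4, and HF·pyridine in THF removes the silyl group, so the route is rejoined at diol 19.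

Step 10. The potassium alkoxides may fragment by retro-aldol cleavage, excess base may epimerise C3 and C3'' (the 2,3-cis flavanone is the less stable isomer), and fluoride displacement on the alkoxy-rich ring may be slow. The fallback generates the alkoxide without free strong base and sets out from diol 19. Me3SiCl and imidazole give the bis(trimethylsilyl) ether F5. Catalytic CsF in DMF at room temperature should unmask each alkoxide in low concentration; the ring closes by the same SNAr and the fluoride leaving the ring carries the chain on while Me3SiF is lost. This returns to 21.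

Step 8. The hindered ketone enolate may be acylated on oxygen, the second deprotonation may be incomplete, and on warming the diketonate may close onto the ortho fluoride to a flavone. The fallback makes the C3–C3'' bond last by oxidative enolate coupling and sets out from acetophenone 6 and diketone 11. The conditions of step 5 with acid chloride 14 turn 6 into 1-[2,4-bis(benzyloxy)-6-fluorophenyl]-3-[4-(benzyloxy)phenyl]propane-1,3-dione F6. A mixture of 11 and F6 is deprotonated with NaH in THF and oxidised with I2 at 0 °C, the established way to 1,1,2,2-tetraacylethanes. The cross-coupled product is separated from the two symmetrical dimers by chromatography, which returns to tetraketone 16 and bypasses 12.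

**Further compounds**

F1 | step 9 | (2S)-1,4-bis[2,4-bis(benzyloxy)-6-fluorophenyl]-2-[(S)-hydroxy(4-methoxyphenyl)methyl]butane-1,4-dione | COc1ccc(cc1)[C@@H](O)[C@@H](C(=O)c1c(F)cc(OCc2ccccc2)cc1OCc1ccccc1)CC(=O)c1c(F)cc(OCc2ccccc2)cc1OCc1ccccc1
F2 | step 9 | tert-butyldimethylsilyl ether of F1 | COc1ccc(cc1)[C@@H](O[Si](C)(C)C(C)(C)C)[C@@H](C(=O)c1c(F)cc(OCc2ccccc2)cc1OCc1ccccc1)CC(=O)c1c(F)cc(OCc2ccccc2)cc1OCc1ccccc1
F3 | step 9 | (3S)-1,4-bis[2,4-bis(benzyloxy)-6-fluorophenyl]-2-[4-(benzyloxy)benzoyl]-3-[(S)-(tert-butyldimethylsilyloxy)(4-methoxyphenyl)methyl]butane-1,4-dione (C3'' labile) | COc1ccc(cc1)[C@@H](O[Si](C)(C)C(C)(C)C)[C@@H](C(=O)c1c(F)cc(OCc2ccccc2)cc1OCc1ccccc1)C(C(=O)c1ccc(OCc2ccccc2)cc1)C(=O)c1c(F)cc(OCc2ccccc2)cc1OCc1ccccc1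
F4 | step 9 | (2S,3S)-1,4-bis[2,4-bis(benzyloxy)-6-fluorophenyl]-2-{(S)-[4-(benzyloxy)phenyl](hydroxy)methyl}-3-[(S)-(tert-butyldimethylsilyloxy)(4-methoxyphenyl)methyl]butane-1,4-dione | COc1ccc(cc1)[C@@H](O[Si](C)(C)C(C)(C)C)[C@@H](C(=O)c1c(F)cc(OCc2ccccc2)cc1OCc1ccccc1)[C@H](C(=O)c1c(F)cc(OCc2ccccc2)cc1OCc1ccccc1)[C@H](O)c1ccc(OCc2ccccc2)cc1
F5 | step 10 | bis(trimethylsilyl) ether of 19 | COc1ccc(cc1)[C@@H](O[Si](C)(C)C)[C@@H](C(=O)c1c(F)cc(OCc2ccccc2)cc1OCc1ccccc1)[C@H](C(=O)c1c(F)cc(OCc2ccccc2)cc1OCc1ccccc1)[C@H](O[Si](C)(C)C)c1ccc(OCc2ccccc2)cc1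
F6 | step 8 | 1-[2,4-bis(benzyloxy)-6-fluorophenyl]-3-[4-(benzyloxy)phenyl]propane-1,3-dione | O=C(CC(=O)c1c(F)cc(OCc2ccccc2)cc1OCc1ccccc1)c1ccc(OCc2ccccc2)cc1
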